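Conventions used throughout: the oxane is numbered O1, C2 (aryl), C3 (side chain), C4 (hydroxyl), C5, C6 (arylethyl arm). In the side chain, C1' is the methine on C3 (C3 of the heptenyl unit) and C3' is the carbinol (C5 of the heptenyl unit). ArT = 4-(triisopropylsilyloxy)phenyl; ArMs = 4-(methanesulfonyloxy)phenyl; R* = (1E,3S,5S)-5-(tert-butyldimethylsilyloxy)-1,7-bis(ArT)hept-1-en-3-yl.

## Analysis of the target

Blepharocalyxin C (26) is a dimeric diarylheptanoid built on one oxane ring: C2 carries a 4-hydroxyphenyl group, C3 a branched (1E)-5-hydroxy-1,7-bis(4-hydroxyphenyl)hept-1-en-3-yl chain, C4 a hydroxyl, C5 nothing, and C6 a 2-(4-hydroxyphenyl)ethyl arm. All six stereocentres are S. In the chair the C2 aryl, the C3 chain and the C6 arm are equatorial (2,3-trans, 2,6-cis) and the C4 hydroxyl is axial. C1' is contiguous with C3 and C2, and the C3' carbinol lies 1,3 to C1'. The sensitive groups are the four phenols, the O1–C2 bond (a 4-hydroxybenzylic ether that ionises easily to a benzylic cation or quinone methide) and the electron-rich (E)-styrene next to the C1' stereocentre. The synthesis is hard because of the contiguous C2–C3–C1' triad with a bulky branch on C3, the axial C4 hydroxyl beside it, and four nearly identical aryl groups of which only the one on C2 sits on an ionisable carbon. The strategy rests on C5: it is the only unsubstituted ring carbon and lies between C4 (a carbinol that can be a carbonyl) and C6, while O1 joins C2 and C6. O1, C2, C3 and C4 can therefore come from an anti β-hydroxy acid, C6 from an aldehyde and C5 from a methylene donor placed on C4, with the C5–C6 bond made last while O1 already links C2 and C6.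

## Retrosynthetic reasoning

**26 from 25 and 24.** The last bonds cut are to protecting groups: S–O cleavage of the aryl methanesulfonate in 25 gives 26, and Si–O cleavage of four silyl ethers in 24 gives 25. The C2 aryl oxygen is held as a sulfonate because that makes the C2 arene electron-poor, which the ring-forming step needs of the O1–C2 bond; the price is one separate deprotection. The other phenols and the C3' oxygen are silyl ethers so that one fluoride treatment frees them together.

**24 from 23.** The C4–H bond is cut to give oxan-4-one 23. The forward reduction has to deliver hydride from the equatorial direction to give the axial alcohol. The gain is that C4 need not be carried as a stereocentre and its carbonyl becomes the handle for ring construction.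

**23 from 22.** The C5–C6 bond is cut and C6 is reconnected to the C4 oxygen, which gives the 4-methylene-1,3-dioxane 22. This is the place to cut because C5 is the lone CH2, flanked by the carbonyl carbon (an enolate position) and by C6 (an oxocarbenium position on O1). The extra acetal ring is not in the target; it exists only to hold O1 and C6 on the molecule so that the C–C bond forms intramolecularly. The forward reaction must ionise the acetal at C6, keep C2 and C3 intact, and close the oxane 2,6-cis.

**22 from 21.** The exocyclic C=CH2 bond is cut back to the lactone carbonyl of dioxanone 21, so C5 arrives as a one-carbon unit. The forward carbonyl methylenation must be non-acidic, because both 21 and 22 are acetals.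

**21 from 19 and 3.** The two acetal C–O bonds at C6 are cut, giving anti β-hydroxy acid 19 and aldehyde 3. Compound 19 holds C2, C3, C4, O1 and the whole side chain. The forward acetalisation must place the arylethyl arm cis to the C2 aryl, which is the all-equatorial and most stable arrangement.

**19 from 17, and 17 from 13 and 15.** The C2–C3 bond is cut as an aldol bond between the enolate of imide 13 and aldehyde 15, with 17 as the adduct. An aldol is chosen because 2,3-trans in the ring corresponds to the anti aldol, and an N-acyloxazolidinone gives that anti relationship with a non-enolisable aryl aldehyde through its chelated enolate. The electron-poor aldehyde 15 is also a good acceptor.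

**13 from 9 and 12.** The styrene C=C bond is cut by cross-metathesis into vinyl compound 9 and styrene 12. A vinyl group is the easiest alkenyl group to place at C1' with stereocontrol, and the aryl can be added before any acid-sensitive intermediate exists.

**9 from 8.** The C1'–vinyl bond is cut as a conjugate addition to enoyl imide 8. The oxazolidinone that will direct the aldol also directs this addition, so one auxiliary sets C1', C3 and C2.

**8 from 5 and 7; 7 from 6.** The enoyl C=C bond is cut by cross-metathesis into terminal alkene 5 and acryloyl imide 7, which comes from auxiliary 6. This avoids an ozonolysis and olefination pair.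

**5 from 4, 3, 2 and 1; 12 from 10; 15 from 14.** The allyl–carbinol bond of 4 is cut as an asymmetric allylation of aldehyde 3, which sets C3'; silylation gives 5. Aldehyde 3 comes from ester 1 through 2 and serves twice: as the source of the C3'–C7' segment and as the C6 donor. Styrene 12 and aldehyde 15 are one step from 10 and 14.

## Alternatives that were turned down

**Alternative 1: oxidative C–H cyclisation forming C2–C3.** The disconnection cuts C2–C3. The open-chain precursor A1 carries the C2 aryl as a 4-silyloxybenzyl ether on the C6 oxygen and has C3 as the α-carbon of a β-keto ester, with a vinyl group standing in for the styrene at C1'. In the forward step DDQ removes hydride from the ArCH2–O group, and the aryl-stabilised oxocarbenium ion is attacked by the enol carbon C3 to give the 2,6-cis 3-methoxycarbonyl oxan-4-one A2.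

- For: a C–H bond serves as the latent electrophile, and no titanium reagent or enol acetal is needed. The C2 aryl is used in its natural electron-rich form, so no sulfonate has to be put on and removed. On these points it is stronger than the chosen route.
- Against: the nucleophile is a fully substituted enol carbon that already bears the branched C1' group, so the new bond creates a quaternary centre between two tertiary carbons. The ester must then be removed and C3 set by equilibration. DDQ would not spare an electron-rich styrene, so the aryl must be added afterwards by metathesis on a more congested alkene. Three other electron-rich arenes with benzylic CH2 groups also compete for the oxidant.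
- Comparison: the chosen route offers C2 and C3 fixed beforehand by a defined anti-aldol, no quaternary centre, and the complete side chain in place before the ring closes.

**Alternative 2: hetero-Diels–Alder forming O1–C2 and C5–C6.** The disconnection cuts both bonds at once. The 1-aryl-3-triethylsilyloxy diene A3, carrying the side chain on its C2, would react with aldehyde A4 under CrCl(L), a trivalent chromium complex of the tridentate Schiff base from cis-1-amino-2-indanol and 3-(1-adamantyl)-5-methylsalicylaldehyde. The product is the 2,6-cis dihydropyran A5, whose C3=C4 silyl enol ether unveils the ketone.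

- For: it is the most convergent of the four, forming two bonds and two stereocentres (C2 and C6) under catalyst control. In step economy and catalytic asymmetric induction it is stronger than the chosen route.
- Against: this catalyst class is at its best with dienes that carry oxygen at the terminus. Here the terminus carries an aryl group and the neighbouring diene carbon a bulky branched chain with two stereocentres, which crowds the endo transition state and introduces matched and mismatched pairing with the catalyst. The diene needs a geometry-defined, α-branched aryl enone and a regioselective enol silylation. C3 is left to a protonation. In A5 the C2–O1 bond is both benzylic to an electron-rich arene and allylic to an enol ether, so it is prone to ionise on the Lewis acid.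
- Comparison: the chosen route offers an intramolecular, substrate-controlled ring closure that does not depend on diene reactivity, with C3 already defined.

**Alternative 3: enzymatic quinone methide cyclisation forming O1–C2.** The disconnection cuts O1–C2. The seco diol A6 has a free 4-hydroxybenzyl group at C2 and all other phenols silylated. An FAD-dependent oxidase of the vanillyl-alcohol oxidase family with O2 would dehydrogenate it to the p-quinone methide, and the C6 hydroxyl would add to give A7.

- For: the conditions are the mildest of all. The free phenol is the recognition element, so no sulfonate is needed and the final deprotection is one step. Here it is stronger than the chosen route.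
- Against: these oxidases accept small 4-alkylphenols, and a large, lipophilic, tetrasilylated substrate is unlikely to fit the active site. The enzyme-bound quinone methide is normally captured by water or tautomerised to the alkene, and C3–H is available for that. The step forms only a C–O bond, so every C–C bond and five stereocentres (C3, C4, C6, C1', C3') must already be set in an acyclic precursor, which lengthens the route.
- Comparison: the chosen route offers a ring closure that makes a C–C bond and a stereocentre together and uses a reaction class with a defined substrate scope.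

Key step: step 15

## Route

Remark on the chemistry: the three phenols not on C2 are carried as triisopropylsilyl ethers because aryl tert-butyldimethylsilyl ethers are not safe towards the hydroperoxide and alkaline peroxide treatments used. The styrene phenol cannot be an acetate because Cp2TiMe2 would methylenate it.

Step 1
Reactants: 1 methyl 3-(4-hydroxyphenyl)propanoate
Product: 2 methyl 3-[4-(triisopropylsilyloxy)phenyl]propanoate
Conditions: i-Pr3SiCl, imidazole, DMF, 23 °C
Reagents that add atoms: triisopropylsilyl chloride, CC(C)[Si](Cl)(C(C)C)C(C)C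
Why: Silylation of a phenol under imidazole catalysis; the triisopropylsilyl ether withstands hydride, organometallic, hydroperoxide and Lewis acid steps and falls to fluoride at the end.

Step 2
Reactants: 2 methyl 3-[4-(triisopropylsilyloxy)phenyl]propanoate
Product: 3 3-[4-(triisopropylsilyloxy)phenyl]propanal
Conditions: i-Bu2AlH (1.05 equiv), CH2Cl2, −78 °C; aq. potassium sodium tartrate
Reagents that add atoms: none
Why: Partial reduction of a methyl ester; the aluminium hemiacetal is stable at −78 °C and releases the aldehyde only on hydrolysis.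

Step 3
Reactants: 3 3-[4-(triisopropylsilyloxy)phenyl]propanal
Product: 4 (3S)-1-[4-(triisopropylsilyloxy)phenyl]hex-5-en-3-ol
Conditions: (+)-Ipc2B(allyl) [from (−)-α-pinene], Et2O, −78 °C; then NaOH, H2O2, 0 → 23 °C
Reagents that add atoms: (+)-B-allyldiisopinocampheylborane, C[C@@H]1[C@H](C[C@H]2C[C@@H]1C2(C)C)B(CC=C)[C@H]1C[C@H]2C[C@@H]([C@@H]1C)C2(C)C
Why: Brown allylation through a chair Zimmerman–Traxler transition state; this antipode of the reagent adds allyl to the Re face of an unbranched aliphatic aldehyde, which should give the (S)-carbinol that becomes C3'.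

Step 4
Reactants: 4 (3S)-1-[4-(triisopropylsilyloxy)phenyl]hex-5-en-3-ol
Product: 5 (3S)-3-(tert-butyldimethylsilyloxy)-1-[4-(triisopropylsilyloxy)phenyl]hex-5-ene
Conditions: t-BuMe2SiCl, imidazole, DMF, 23 °C
Reagents that add atoms: tert-butyldimethylsilyl chloride, CC(C)(C)[Si](C)(C)Cl
Why: Silylation of a secondary alcohol; the alkyl silyl ether survives every later step up to the fluoride treatment.

Step 5
Reactants: 6 (4S)-4-benzyloxazolidin-2-one
Product: 7 (4S)-3-acryloyl-4-benzyloxazolidin-2-one
Conditions: MeMgBr, THF, 0 °C; acryloyl chloride, −78 → 0 °C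
Reagents that add atoms: acryloyl chloride, C=CC(Cl)=O
Why: N-Acylation of the bromomagnesium salt of the oxazolidinone; the magnesium counter-ion and low temperature suppress anionic polymerisation of the acryloyl group.

Step 6
Reactants: 5 (3S)-3-(tert-butyldimethylsilyloxy)-1-[4-(triisopropylsilyloxy)phenyl]hex-5-ene; 7 (4S)-3-acryloyl-4-benzyloxazolidin-2-one
Product: 8 (4S)-4-benzyl-3-[(2E,5S)-5-(tert-butyldimethylsilyloxy)-7-(ArT)hept-2-enoyl]oxazolidin-2-one
Conditions: second-generation Grubbs catalyst RuCl2(=CHPh)(H2IMes)(PCy3) (5 mol %), 7 (2 equiv), CH2Cl2, 40 °C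
Reagents that add atoms: none
Why: Olefin cross-metathesis between an unhindered terminal alkene and an electron-poor acryloyl imide, which should be selective for the cross product and for the E isomer.

Step 7
Reactants: 8 (4S)-4-benzyl-3-[(2E,5S)-5-(tert-butyldimethylsilyloxy)-7-(ArT)hept-2-enoyl]oxazolidin-2-one
Product: 9 (4S)-4-benzyl-3-[(3R,5S)-5-(tert-butyldimethylsilyloxy)-3-ethenyl-7-(ArT)heptanoyl]oxazolidin-2-one
Conditions: CH2=CHMgBr, CuBr·SMe2, THF/Me2S, −78 → −20 °C; aq. NH4Cl
Reagents that add atoms: vinylmagnesium bromide, C=C[Mg]Br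
Why: Copper-mediated conjugate addition to an N-enoyloxazolidinone; in the magnesium-chelated syn-s-cis conformer the vinyl group should add to the face away from the benzyl group, which sets C1'.

Step 8
Reactants: 10 4-acetoxystyrene
Product: 12 4-(triisopropylsilyloxy)styrene, via 4-vinylphenol 11 (not isolated)
Conditions: K2CO3 (cat.), MeOH, 0 °C; AcOH, solvent exchange in the cold; then i-Pr3SiCl, imidazole, DMF, 23 °C
Reagents that add atoms: triisopropylsilyl chloride, CC(C)[Si](Cl)(C(C)C)C(C)C
Why: Methanolysis of the aryl acetate, then silylation; 4-vinylphenol polymerises when concentrated and is therefore silylated without isolation.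

Step 9
Reactants: 9 (4S)-4-benzyl-3-[(3R,5S)-5-(tert-butyldimethylsilyloxy)-3-ethenyl-7-(ArT)heptanoyl]oxazolidin-2-one; 12 4-(triisopropylsilyloxy)styrene
Product: 13 (4S)-4-benzyl-3-[(3R,5S)-5-(tert-butyldimethylsilyloxy)-7-(ArT)-3-[(E)-2-(ArT)ethenyl]heptanoyl]oxazolidin-2-one
Conditions: second-generation Grubbs catalyst RuCl2(=CHPh)(H2IMes)(PCy3) (5–10 mol %), 12 (3 equiv), CH2Cl2, 40 °C
Reagents that add atoms: none
Why: Olefin cross-metathesis; the allylically branched alkene of 9 does not homodimerise, the styrene is the reactive partner, and the E aryl alkene is the thermodynamic product.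

Step 10
Reactants: 14 4-hydroxybenzaldehyde
Product: 15 4-formylphenyl methanesulfonate
Conditions: MeSO2Cl, Et3N, CH2Cl2, 0 °C
Reagents that add atoms: methanesulfonyl chloride, CS(Cl)(=O)=O
Why: Sulfonylation of a phenol; the sulfonate makes the aldehyde a better acceptor and later protects the benzylic C2–O1 bond from ionisation.

Step 11
Reactants: 13 (4S)-4-benzyl-3-[(3R,5S)-5-(tert-butyldimethylsilyloxy)-7-(ArT)-3-[(E)-2-(ArT)ethenyl]heptanoyl]oxazolidin-2-one; 15 4-formylphenyl methanesulfonate
Product: 17 (4S)-4-benzyl-3-[(2R,3S)-3-hydroxy-3-(ArMs)-2-(R*)propanoyl]oxazolidin-2-one, via aldol trimethylsilyl ether 16 (not isolated)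
Conditions: MgCl2 (0.3 equiv), Et3N, Me3SiCl, EtOAc, 23 °C; then MeOH, CF3CO2H (cat.), 23 °C
Reagents that add atoms: none
Why: Magnesium-halide-catalysed anti-aldol of an N-acyloxazolidinone with a non-enolisable aryl aldehyde (Evans anti-aldol); the chelated Z-enolate should react through a boat transition state on the face away from the benzyl group, which sets the carbons that become C3 and C2 as the anti pair. Silylation of the aldolate turns the magnesium over, and the labile trimethylsilyl ether is removed by acidic methanol.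

Step 12
Reactants: 17 (4S)-4-benzyl-3-[(2R,3S)-3-hydroxy-3-(ArMs)-2-(R*)propanoyl]oxazolidin-2-one
Product: 19 (2R,3S)-3-hydroxy-3-(ArMs)-2-(R*)propanoic acid, via peroxy acid 18 (not isolated)
Conditions: LiOH, H2O2, THF/H2O, 0 °C; aq. Na2SO3; then HCl to pH 3
Reagents that add atoms: hydrogen peroxide (as LiOOH), OO
Why: Hydroperoxide attacks the exocyclic imide carbonyl selectively even for α-branched acyl groups; sulfite reduces the percarboxylate before acidification, so the styrene is never exposed to a neutral peracid, and the auxiliary 6 is recovered.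

Step 13
Reactants: 19 (2R,3S)-3-hydroxy-3-(ArMs)-2-(R*)propanoic acid; 3 3-[4-(triisopropylsilyloxy)phenyl]propanal
Product: 21 (2R,5R,6S)-6-(ArMs)-5-(R*)-2-[2-(ArT)ethyl]-1,3-dioxan-4-one, via bis(trimethylsilyl) derivative 20 (not isolated)
Conditions: (Me3Si)2NH, CH2Cl2, 23 °C, evaporation; then 3, Me3SiOTf (0.2 equiv), CH2Cl2, −78 °C; pyridine quench
Reagents that add atoms: none
Why: Silyl-transfer acetalisation of a silyl ester/silyl ether pair with an aldehyde, with loss of hexamethyldisiloxane; the acetal carbon should settle cis to the aryl because the chair with aryl, side chain and arylethyl arm all equatorial is the most stable and the reaction equilibrates.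

Step 14
Reactants: 21 (2R,5R,6S)-6-(ArMs)-5-(R*)-2-[2-(ArT)ethyl]-1,3-dioxan-4-one
Product: 22 (2R,5R,6S)-6-(ArMs)-5-(R*)-2-[2-(ArT)ethyl]-4-methylidene-1,3-dioxane
Conditions: Cp2TiMe2 (3 equiv), THF, 65 °C, dark; filtration through basic Al2O3
Reagents that add atoms: dimethyltitanocene, C[Ti+2]C.c1cc[cH-]c1.c1cc[cH-]c1
Why: Petasis methylenation; thermolysis gives Cp2Ti=CH2, which converts the lactone carbonyl into the exocyclic enol ether through an oxatitanacyclobutane. The reagent is not acidic and 21 has no other carbonyl group, so acetal, sulfonate and silyl ethers should be left alone.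

Step 15
Reactants: 22 (2R,5R,6S)-6-(ArMs)-5-(R*)-2-[2-(ArT)ethyl]-4-methylidene-1,3-dioxane
Product: 23 (2S,3R,6S)-2-(ArMs)-3-(R*)-6-[2-(ArT)ethyl]oxan-4-one
Conditions: Me2AlCl (1.5 equiv), CH2Cl2, −78 → −30 °C; aq. NaHCO3
Reagents that add atoms: none
Why: Me2AlCl binds the enol ether oxygen of 22 and the bond between that oxygen and the acetal carbon breaks, giving an O1=C6 oxocarbenium ion tethered through O1–C2–C3 to an aluminium enolate whose nucleophilic carbon is the former methylene, C5. C5 then adds to C6, which forms the C5–C6 bond and the oxan-4-one; this is the Petasis–Ferrier rearrangement of a 4-methylene-1,3-dioxane, a known reaction class that includes 5-substituted substrates. The oxane closes by a 6-(enolendo)-endo-trig cyclisation, with both the enolate C=C and the C=O+ bond inside the forming ring. The new stereocentre C6 is controlled by the chair transition state: with the C2 aryl and the C3 chain equatorial, the oxocarbenium ion places its arylethyl arm equatorial, so the ring should close 2,6-cis. C2 and C3 are not touched because only the C5 side is an enolate. The step needs ionisation at the acetal carbon and not at benzylic C2; the electron-withdrawing sulfonate on the C2 arene disfavours a C2 cation while the acetal carbon is activated by two oxygens. It also needs capture of the cation by the enolate and not by the styrene π bond; the aluminium enolate is by far the stronger nucleophile and sits in the same ion pair, and the low temperature favours this fast collapse.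

Step 16
Reactants: 23 (2S,3R,6S)-2-(ArMs)-3-(R*)-6-[2-(ArT)ethyl]oxan-4-one
Product: 24 (2S,3S,4S,6S)-2-(ArMs)-3-(R*)-6-[2-(ArT)ethyl]oxan-4-ol
Conditions: LiBH(s-Bu)3, THF, −78 °C; then NaOH, H2O2, 0 °C
Reagents that add atoms: none
Why: The bulky trialkylborohydride should attack the conformationally locked oxan-4-one from the equatorial direction, away from the axial hydrogens at C2 and C6, which gives the axial (4S) alcohol.

Step 17
Reactants: 24 (2S,3S,4S,6S)-2-(ArMs)-3-(R*)-6-[2-(ArT)ethyl]oxan-4-ol
Product: 25 4-[(2S,3S,4S,6S)-4-hydroxy-3-[(1E,3S,5S)-5-hydroxy-1,7-bis(4-hydroxyphenyl)hept-1-en-3-yl]-6-[2-(4-hydroxyphenyl)ethyl]oxan-2-yl]phenyl methanesulfonate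
Conditions: Bu4NF (6 equiv), THF, 0 → 23 °C; aq. NH4Cl
Reagents that add atoms: none
Why: Fluoride cleaves the three aryl triisopropylsilyl ethers and the secondary tert-butyldimethylsilyl ether in one operation; the aryl sulfonate keeps the C2 arene electron-poor until the last step.

Step 18
Reactants: 25 4-[(2S,3S,4S,6S)-4-hydroxy-3-[(1E,3S,5S)-5-hydroxy-1,7-bis(4-hydroxyphenyl)hept-1-en-3-yl]-6-[2-(4-hydroxyphenyl)ethyl]oxan-2-yl]phenyl methanesulfonate
Product: 26 blepharocalyxin C, (2S,3S,4S,6S)-3-[(1E,3S,5S)-5-hydroxy-1,7-bis(4-hydroxyphenyl)hept-1-en-3-yl]-2-(4-hydroxyphenyl)-6-[2-(4-hydroxyphenyl)ethyl]oxan-4-ol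
Conditions: KOH, MeOH/H2O (4:1), 50 °C, argon; then aq. HCl to pH 6
Reagents that add atoms: none
Why: Alkaline cleavage of an aryl methanesulfonate at sulfur; water in the medium leads to methanesulfonate salt and not to a methylating ester, argon protects the phenolates, and the equatorial C2 aryl is the thermodynamic arrangement, so a reversible opening at C2 would not change the configuration.

## Compound list

1 | methyl 3-(4-hydroxyphenyl)propanoate | COC(=O)CCc1ccc(O)cc1 | starting material
2 | methyl 3-[4-(triisopropylsilyloxy)phenyl]propanoate | COC(=O)CCc1ccc(O[Si](C(C)C)(C(C)C)C(C)C)cc1 | intermediate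
3 | 3-[4-(triisopropylsilyloxy)phenyl]propanal | O=CCCc1ccc(O[Si](C(C)C)(C(C)C)C(C)C)cc1 | intermediate
4 | (3S)-1-[4-(triisopropylsilyloxy)phenyl]hex-5-en-3-ol | C=CC[C@@H](O)CCc1ccc(O[Si](C(C)C)(C(C)C)C(C)C)cc1 | intermediate
5 | (3S)-3-(tert-butyldimethylsilyloxy)-1-[4-(triisopropylsilyloxy)phenyl]hex-5-ene | C=CC[C@@H](O[Si](C)(C)C(C)(C)C)CCc1ccc(O[Si](C(C)C)(C(C)C)C(C)C)cc1 | intermediate
6 | (4S)-4-benzyloxazolidin-2-one | O=C1N[C@@H](Cc2ccccc2)CO1 | starting material
7 | (4S)-3-acryloyl-4-benzyloxazolidin-2-one | C=CC(=O)N1[C@@H](Cc2ccccc2)COC1=O | intermediate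
8 | (4S)-4-benzyl-3-[(2E,5S)-5-(tert-butyldimethylsilyloxy)-7-[4-(triisopropylsilyloxy)phenyl]hept-2-enoyl]oxazolidin-2-one | O=C(/C=C/C[C@@H](O[Si](C)(C)C(C)(C)C)CCc1ccc(O[Si](C(C)C)(C(C)C)C(C)C)cc1)N1[C@@H](Cc2ccccc2)COC1=O | intermediate
9 | (4S)-4-benzyl-3-[(3R,5S)-5-(tert-butyldimethylsilyloxy)-3-ethenyl-7-[4-(triisopropylsilyloxy)phenyl]heptanoyl]oxazolidin-2-one | C=C[C@H](C[C@@H](O[Si](C)(C)C(C)(C)C)CCc1ccc(O[Si](C(C)C)(C(C)C)C(C)C)cc1)CC(=O)N1[C@@H](Cc2ccccc2)COC1=O | intermediate
10 | 4-acetoxystyrene | CC(=O)Oc1ccc(C=C)cc1 | starting material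
11 | 4-vinylphenol (not isolated) | Oc1ccc(C=C)cc1 | intermediate
12 | 4-(triisopropylsilyloxy)styrene | C=Cc1ccc(O[Si](C(C)C)(C(C)C)C(C)C)cc1 | intermediate
13 | (4S)-4-benzyl-3-[(3R,5S)-5-(tert-butyldimethylsilyloxy)-7-[4-(triisopropylsilyloxy)phenyl]-3-[(E)-2-[4-(triisopropylsilyloxy)phenyl]ethenyl]heptanoyl]oxazolidin-2-one | CC(C)[Si](Oc1ccc(/C=C/[C@H](C[C@@H](O[Si](C)(C)C(C)(C)C)CCc2ccc(O[Si](C(C)C)(C(C)C)C(C)C)cc2)CC(=O)N2[C@@H](Cc3ccccc3)COC2=O)cc1)(C(C)C)C(C)C | intermediate
14 | 4-hydroxybenzaldehyde | O=Cc1ccc(O)cc1 | starting material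
15 | 4-formylphenyl methanesulfonate | CS(=O)(=O)Oc1ccc(C=O)cc1 | intermediate
16 | trimethylsilyl ether of aldol adduct 17 (not isolated) | CC(C)[Si](Oc1ccc(/C=C/[C@H](C[C@@H](O[Si](C)(C)C(C)(C)C)CCc2ccc(O[Si](C(C)C)(C(C)C)C(C)C)cc2)[C@@H](C(=O)N2[C@@H](Cc3ccccc3)COC2=O)[C@@H](c2ccc(OS(C)(=O)=O)cc2)O[Si](C)(C)C)cc1)(C(C)C)C(C)C | intermediate
17 | (4S)-4-benzyl-3-[(2R,3S)-3-hydroxy-3-[4-(methanesulfonyloxy)phenyl]-2-(R*)propanoyl]oxazolidin-2-one | CC(C)[Si](Oc1ccc(/C=C/[C@H](C[C@@H](O[Si](C)(C)C(C)(C)C)CCc2ccc(O[Si](C(C)C)(C(C)C)C(C)C)cc2)[C@@H](C(=O)N2[C@@H](Cc3ccccc3)COC2=O)[C@@H](c2ccc(OS(C)(=O)=O)cc2)O)cc1)(C(C)C)C(C)C | intermediate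
18 | peroxy acid corresponding to 19 (not isolated) | CC(C)[Si](Oc1ccc(/C=C/[C@H](C[C@@H](O[Si](C)(C)C(C)(C)C)CCc2ccc(O[Si](C(C)C)(C(C)C)C(C)C)cc2)[C@@H](C(=O)OO)[C@@H](c2ccc(OS(C)(=O)=O)cc2)O)cc1)(C(C)C)C(C)C | intermediate
19 | (2R,3S)-3-hydroxy-3-[4-(methanesulfonyloxy)phenyl]-2-(R*)propanoic acid | CC(C)[Si](Oc1ccc(/C=C/[C@H](C[C@@H](O[Si](C)(C)C(C)(C)C)CCc2ccc(O[Si](C(C)C)(C(C)C)C(C)C)cc2)[C@@H](C(=O)O)[C@@H](c2ccc(OS(C)(=O)=O)cc2)O)cc1)(C(C)C)C(C)C | intermediate
20 | trimethylsilyl ester and trimethylsilyl ether of 19 (not isolated) | CC(C)[Si](Oc1ccc(/C=C/[C@H](C[C@@H](O[Si](C)(C)C(C)(C)C)CCc2ccc(O[Si](C(C)C)(C(C)C)C(C)C)cc2)[C@@H](C(=O)O[Si](C)(C)C)[C@@H](c2ccc(OS(C)(=O)=O)cc2)O[Si](C)(C)C)cc1)(C(C)C)C(C)C | intermediate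
21 | (2R,5R,6S)-6-[4-(methanesulfonyloxy)phenyl]-5-(R*)-2-[2-[4-(triisopropylsilyloxy)phenyl]ethyl]-1,3-dioxan-4-one | CC(C)[Si](Oc1ccc(/C=C/[C@H](C[C@@H](O[Si](C)(C)C(C)(C)C)CCc2ccc(O[Si](C(C)C)(C(C)C)C(C)C)cc2)[C@@H]2[C@@H](c3ccc(OS(C)(=O)=O)cc3)O[C@@H](CCc3ccc(O[Si](C(C)C)(C(C)C)C(C)C)cc3)OC2=O)cc1)(C(C)C)C(C)C | intermediate
22 | (2R,5R,6S)-6-[4-(methanesulfonyloxy)phenyl]-5-(R*)-2-[2-[4-(triisopropylsilyloxy)phenyl]ethyl]-4-methylidene-1,3-dioxane | CC(C)[Si](Oc1ccc(/C=C/[C@H](C[C@@H](O[Si](C)(C)C(C)(C)C)CCc2ccc(O[Si](C(C)C)(C(C)C)C(C)C)cc2)[C@@H]2[C@@H](c3ccc(OS(C)(=O)=O)cc3)O[C@@H](CCc3ccc(O[Si](C(C)C)(C(C)C)C(C)C)cc3)OC2=C)cc1)(C(C)C)C(C)C | intermediate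
23 | (2S,3R,6S)-2-[4-(methanesulfonyloxy)phenyl]-3-(R*)-6-[2-[4-(triisopropylsilyloxy)phenyl]ethyl]oxan-4-one | CC(C)[Si](Oc1ccc(/C=C/[C@H](C[C@@H](O[Si](C)(C)C(C)(C)C)CCc2ccc(O[Si](C(C)C)(C(C)C)C(C)C)cc2)[C@@H]2[C@@H](c3ccc(OS(C)(=O)=O)cc3)O[C@@H](CCc3ccc(O[Si](C(C)C)(C(C)C)C(C)C)cc3)CC2=O)cc1)(C(C)C)C(C)C | intermediate
24 | (2S,3S,4S,6S)-2-[4-(methanesulfonyloxy)phenyl]-3-(R*)-6-[2-[4-(triisopropylsilyloxy)phenyl]ethyl]oxan-4-ol | CC(C)[Si](Oc1ccc(/C=C/[C@H](C[C@@H](O[Si](C)(C)C(C)(C)C)CCc2ccc(O[Si](C(C)C)(C(C)C)C(C)C)cc2)[C@@H]2[C@@H](c3ccc(OS(C)(=O)=O)cc3)O[C@@H](CCc3ccc(O[Si](C(C)C)(C(C)C)C(C)C)cc3)C[C@@H]2O)cc1)(C(C)C)C(C)C | intermediate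
25 | 4-[(2S,3S,4S,6S)-4-hydroxy-3-[(1E,3S,5S)-5-hydroxy-1,7-bis(4-hydroxyphenyl)hept-1-en-3-yl]-6-[2-(4-hydroxyphenyl)ethyl]oxan-2-yl]phenyl methanesulfonate | Oc1ccc(/C=C/[C@H](C[C@@H](O)CCc2ccc(O)cc2)[C@@H]2[C@@H](c3ccc(OS(C)(=O)=O)cc3)O[C@@H](CCc3ccc(O)cc3)C[C@@H]2O)cc1 | intermediate
26 | blepharocalyxin C | Oc1ccc(/C=C/[C@H](C[C@@H](O)CCc2ccc(O)cc2)[C@@H]2[C@@H](c3ccc(O)cc3)O[C@@H](CCc3ccc(O)cc3)C[C@@H]2O)cc1 | target

## Step count and least certain steps

Total: 18 steps. Longest linear sequence: 15 steps (steps 1–4, 6, 7, 9, 11–18, from 1).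

**Step 15 (key step).** Three processes may interfere:
- capture of the C6 oxocarbenium ion by the electron-rich styrene π bond (a Prins-type closure through the alkene carbon next to C1', also six-membered);
- ionisation of the benzylic C2–O1 bond in spite of the sulfonate;
- hydrolysis of the enol acetal before it rearranges.

The first is the one specific to this substrate. The fallback removes the styrene from the key step: it sets out from 9 and returns at 23. Compound 9 is taken through the conditions of steps 11 to 15 with the vinyl group in place of the styryl group. This gives in turn the vinyl aldol trimethylsilyl ether F1 (not isolated), the vinyl aldol adduct F2, the vinyl peroxy acid F3 (not isolated), the vinyl β-hydroxy acid F4, its bis(trimethylsilyl) derivative F5 (not isolated), the vinyl dioxanone F6, the vinyl enol acetal F7 and the vinyl oxan-4-one F8. Cross-metathesis of F8 with 12 under the second-generation Grubbs catalyst RuCl2(=CHPh)(H2IMes)(PCy3) then gives 23.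

**Step 11.** The acyl group of 13 is branched at the β-carbon, so enolisation and addition under the mild magnesium conditions may be slow, and silylation of the aldehyde or retro-aldol equilibration may erode conversion or the anti preference. The fallback separates the two stereocentres and sets out from 13 and 15, returning at 17. Aldehyde 15 is oxidised (NaClO2, NaH2PO4, 2-methylbut-2-ene) to 4-(methanesulfonyloxy)benzoic acid F9 and converted with (COCl)2 into 4-(methanesulfonyloxy)benzoyl chloride F10. The sodium enolate of 13 (NaN(SiMe3)2, THF, −78 °C) is acylated by F10 on the face away from the benzyl group to give the β-keto imide F11, whose α-centre is configurationally stable. Corey–Bakshi–Shibata reduction of the aryl ketone with BH3·SMe2 and 1-methyl-3,3-diphenyl-tetrahydro-1H,3H-pyrrolo[1,2-c][1,3,2]oxazaborole (enantiomer chosen for the S alcohol) then sets the carbinol under catalyst control and gives 17.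

**Step 14.** The lactone carbonyl of 21 is flanked by the bulky C5 substituent, so the titanium methylidene may add slowly and the reagent may decompose first; the acid-labile enol acetal may also hydrolyse on isolation. The fallback brings C5 in as a malonate carbon and needs no carbonyl olefination; it sets out from 19 and returns at 23. Activation of 19 with carbonyldiimidazole and chain extension with KO2CCH2CO2Me, MgCl2 and Et3N gives the δ-hydroxy-β-keto ester F12. A Maitland–Japp condensation of F12 with 3 promoted by Yb(OTf)3 (Knoevenagel condensation, then oxa-Michael closure to the 2,6-cis ring) gives the oxan-4-one carboxylate F13. Heating F13 with LiCl in wet DMSO at 130 °C removes the methoxycarbonyl group and gives 23.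

**Step 9.** The vinyl group of 9 sits on a tertiary carbon with two branches, so the ruthenium carbene may load slowly and the styrene may be consumed by homodimerisation. The fallback forms the aryl–alkene bond instead and sets out from 9, returning at 13. A Heck reaction of 9 with (4-iodophenoxy)triisopropylsilane F14 (from 4-iodophenol and i-Pr3SiCl) under Pd(OAc)2, Bu4NCl and NaHCO3 in DMF at 60 °C should give the E styrene 13.

## Further compounds

F1 | step 15 | trimethylsilyl ether of F2 (not isolated) | C=C[C@H](C[C@@H](O[Si](C)(C)C(C)(C)C)CCc1ccc(O[Si](C(C)C)(C(C)C)C(C)C)cc1)[C@@H](C(=O)N1[C@@H](Cc2ccccc2)COC1=O)[C@@H](c1ccc(OS(C)(=O)=O)cc1)O[Si](C)(C)C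
F2 | step 15 | vinyl aldol adduct: analogue of 17 with ethenyl in place of the (E)-2-arylethenyl group | C=C[C@H](C[C@@H](O[Si](C)(C)C(C)(C)C)CCc1ccc(O[Si](C(C)C)(C(C)C)C(C)C)cc1)[C@@H](C(=O)N1[C@@H](Cc2ccccc2)COC1=O)[C@@H](c1ccc(OS(C)(=O)=O)cc1)O
F3 | step 15 | vinyl peroxy acid: analogue of 18 (not isolated) | C=C[C@H](C[C@@H](O[Si](C)(C)C(C)(C)C)CCc1ccc(O[Si](C(C)C)(C(C)C)C(C)C)cc1)[C@@H](C(=O)OO)[C@@H](c1ccc(OS(C)(=O)=O)cc1)O
F4 | step 15 | vinyl β-hydroxy acid: analogue of 19 | C=C[C@H](C[C@@H](O[Si](C)(C)C(C)(C)C)CCc1ccc(O[Si](C(C)C)(C(C)C)C(C)C)cc1)[C@@H](C(=O)O)[C@@H](c1ccc(OS(C)(=O)=O)cc1)O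
F5 | step 15 | bis(trimethylsilyl) derivative of F4 (not isolated) | C=C[C@H](C[C@@H](O[Si](C)(C)C(C)(C)C)CCc1ccc(O[Si](C(C)C)(C(C)C)C(C)C)cc1)[C@@H](C(=O)O[Si](C)(C)C)[C@@H](c1ccc(OS(C)(=O)=O)cc1)O[Si](C)(C)C
F6 | step 15 | vinyl dioxanone: analogue of 21 | C=C[C@H](C[C@@H](O[Si](C)(C)C(C)(C)C)CCc1ccc(O[Si](C(C)C)(C(C)C)C(C)C)cc1)[C@@H]1[C@@H](c2ccc(OS(C)(=O)=O)cc2)O[C@@H](CCc2ccc(O[Si](C(C)C)(C(C)C)C(C)C)cc2)OC1=O
F7 | step 15 | vinyl enol acetal: analogue of 22 | C=C[C@H](C[C@@H](O[Si](C)(C)C(C)(C)C)CCc1ccc(O[Si](C(C)C)(C(C)C)C(C)C)cc1)[C@@H]1[C@@H](c2ccc(OS(C)(=O)=O)cc2)O[C@@H](CCc2ccc(O[Si](C(C)C)(C(C)C)C(C)C)cc2)OC1=C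
F8 | step 15 | vinyl oxan-4-one: analogue of 23 | C=C[C@H](C[C@@H](O[Si](C)(C)C(C)(C)C)CCc1ccc(O[Si](C(C)C)(C(C)C)C(C)C)cc1)[C@@H]1[C@@H](c2ccc(OS(C)(=O)=O)cc2)O[C@@H](CCc2ccc(O[Si](C(C)C)(C(C)C)C(C)C)cc2)CC1=O
F9 | step 11 | 4-(methanesulfonyloxy)benzoic acid | CS(=O)(=O)Oc1ccc(C(=O)O)cc1
F10 | step 11 | 4-(methanesulfonyloxy)benzoyl chloride | CS(=O)(=O)Oc1ccc(C(Cl)=O)cc1
F11 | step 11 | (4S)-4-benzyl-3-[(2R)-3-[4-(methanesulfonyloxy)phenyl]-3-oxo-2-(R*)propanoyl]oxazolidin-2-one | CC(C)[Si](Oc1ccc(/C=C/[C@H](C[C@@H](O[Si](C)(C)C(C)(C)C)CCc2ccc(O[Si](C(C)C)(C(C)C)C(C)C)cc2)[C@@H](C(=O)N2[C@@H](Cc3ccccc3)COC2=O)C(=O)c2ccc(OS(C)(=O)=O)cc2)cc1)(C(C)C)C(C)C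
F12 | step 14 | methyl (4R,5S)-5-hydroxy-5-[4-(methanesulfonyloxy)phenyl]-3-oxo-4-(R*)pentanoate | CC(C)[Si](Oc1ccc(/C=C/[C@H](C[C@@H](O[Si](C)(C)C(C)(C)C)CCc2ccc(O[Si](C(C)C)(C(C)C)C(C)C)cc2)[C@@H](C(=O)CC(=O)OC)[C@@H](c2ccc(OS(C)(=O)=O)cc2)O)cc1)(C(C)C)C(C)C
F13 | step 14 | methyl ester of the C5 carboxylic acid of 23 (keto and enol forms, C5 unassigned) | CC(C)[Si](Oc1ccc(/C=C/[C@H](C[C@@H](O[Si](C)(C)C(C)(C)C)CCc2ccc(O[Si](C(C)C)(C(C)C)C(C)C)cc2)[C@@H]2[C@@H](c3ccc(OS(C)(=O)=O)cc3)O[C@@H](CCc3ccc(O[Si](C(C)C)(C(C)C)C(C)C)cc3)C(C(=O)OC)C2=O)cc1)(C(C)C)C(C)C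
F14 | step 9 | (4-iodophenoxy)triisopropylsilane | CC(C)[Si](Oc1ccc(I)cc1)(C(C)C)C(C)C
A1 | alternative 1 | open-chain 4-(tert-butyldimethylsilyloxy)benzyl ether of the C6 carbinol with C3 as a methyl β-keto ester carbon and ethenyl on C1' | C=C[C@H](C[C@@H](O[Si](C)(C)C(C)(C)C)CCc1ccc(O[Si](C)(C)C(C)(C)C)cc1)C(C(=O)OC)C(=O)C[C@H](CCc1ccc(O[Si](C)(C)C(C)(C)C)cc1)OCc1ccc(O[Si](C)(C)C(C)(C)C)cc1
A2 | alternative 1 | 2,6-cis 3-methoxycarbonyl oxan-4-one with ethenyl on C1' | C=C[C@H](C[C@@H](O[Si](C)(C)C(C)(C)C)CCc1ccc(O[Si](C)(C)C(C)(C)C)cc1)[C@]2(C(=O)OC)[C@@H](c3ccc(O[Si](C)(C)C(C)(C)C)cc3)O[C@@H](CCc3ccc(O[Si](C)(C)C(C)(C)C)cc3)CC2=O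
A3 | alternative 2 | (E)-1-aryl-3-(triethylsilyloxy)buta-1,3-diene carrying the full side chain on its C2 | CC(C)(C)[Si](C)(C)Oc1ccc(/C=C/[C@H](C[C@@H](O[Si](C)(C)C(C)(C)C)CCc2ccc(O[Si](C)(C)C(C)(C)C)cc2)C(=C/c2ccc(O[Si](C)(C)C(C)(C)C)cc2)\C(=C)O[Si](CC)(CC)CC)cc1
A4 | alternative 2 | 3-[4-(tert-butyldimethylsilyloxy)phenyl]propanal | CC(C)(C)[Si](C)(C)Oc1ccc(CCC=O)cc1
A5 | alternative 2 | 2,6-cis dihydropyran with a C3=C4 triethylsilyl enol ether and the full side chain | CC(C)(C)[Si](C)(C)Oc1ccc(/C=C/[C@H](C[C@@H](O[Si](C)(C)C(C)(C)C)CCc2ccc(O[Si](C)(C)C(C)(C)C)cc2)C2=C(O[Si](CC)(CC)CC)C[C@H](CCc3ccc(O[Si](C)(C)C(C)(C)C)cc3)O[C@@H]2c3ccc(O[Si](C)(C)C(C)(C)C)cc3)cc1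
A6 | alternative 3 | seco C4,C6-diol with a free 4-hydroxybenzyl group at C2 and four silyl ethers | CC(C)(C)[Si](C)(C)Oc1ccc(/C=C/[C@H](C[C@@H](O[Si](C)(C)C(C)(C)C)CCc2ccc(O[Si](C)(C)C(C)(C)C)cc2)[C@H](Cc2ccc(O)cc2)[C@@H](O)C[C@@H](O)CCc2ccc(O[Si](C)(C)C(C)(C)C)cc2)cc1
A7 | alternative 3 | blepharocalyxin C carrying four silyl ethers (three phenols and the C3' hydroxyl) | CC(C)(C)[Si](C)(C)Oc1ccc(/C=C/[C@H](C[C@@H](O[Si](C)(C)C(C)(C)C)CCc2ccc(O[Si](C)(C)C(C)(C)C)cc2)[C@@H]2[C@@H](c3ccc(O)cc3)O[C@@H](CCc3ccc(O[Si](C)(C)C(C)(C)C)cc3)C[C@@H]2O)cc1
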